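**Retrosynthetic overview**

1. Locants: C1 (CH–O-methacryloyl), C2 (CH2), C3 (CH–O-isobutyryl), C4 (C–CH3), C5 (CH), C6 (C=O), C7 (=CH), C8 (=C–CH3), C9 (CH), C10 (CH), C11 (CMe2). Ring A is the cyclohexenone C5–C10, ring B the cyclobutane C4–C5–C10–C9, ring C the seven-membered ring C1–C4/C9–C11.
2. Feature: C6=O of ring A and C3 of ring C (a ketone at the key step) stand 1,4 across the cyclobutane bond C4–C5. Two enolate carbons joined under oxidation make this dissonant pair directly.
3. Target ⇐ C1-hydroxy C3-ketone 16 (Evans–Tishchenko reaction, then acylation) ⇐ epoxy diketone 15 ⇐ (C4–C5, ring B) cis-fused bicyclic epoxy ketone 13. The C1–C2 oxirane replaces a C1 silyl ether so that C2 cannot enolize.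
4. 13 ⇐ 11 ⇐ 9: ring C is closed at C4–C9 by oxidative coupling of the chain silyl enol ether with the γ-carbon of the ring A silyl dienol ether.
5. 9 ⇐ (+)-3-carene (ring A, C10, C11) + pent-1-yn-3-one + B2pin2. Ring order: A (from carene), C (step 6), B (step 8).

Key step: step 8

Remark: C1 is introduced without control in step 4 and C4 stays epimerizable until step 8. Compounds 7–12 are therefore epimer mixtures at these centres, and their SMILES leave them open.

Step 1
Reactants: 1 (+)-3-carene
Product: 2 car-3-en-5-one
Conditions: t-BuOOH (70% aq.), CrO3 (5 mol%), CH2Cl2, rt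
Reagents that add atoms: tert-butyl hydroperoxide, CC(C)(C)OO
Why: Chromium-catalysed allylic oxidation should attack the ring methylene that is remote from the vinylic methyl and flanked by the cyclopropane, giving the conjugated cyclopropyl enone without touching either stereocentre.

Step 2
Reactants: 2 car-3-en-5-one
Product: 3 (S)-5-(2-bromopropan-2-yl)-3-methylcyclohex-2-en-1-one
Conditions: HBr (33% in AcOH), CH2Cl2, 0 °C
Reagents that add atoms: hydrogen bromide, Br
Why: Acid-mediated homoconjugate opening of the cyclopropyl ketone (the bond from the carbonyl α-carbon to CMe2 breaks to a tertiary cation that bromide captures) should give the tertiary bromide, and the CH that becomes C10 keeps its configuration.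

Step 3
Reactants: 3 (S)-5-(2-bromopropan-2-yl)-3-methylcyclohex-2-en-1-one; 4 pent-1-yn-3-one
Product: 5 (S)-3-methyl-5-[(E)-2-methyl-5-oxohept-3-en-2-yl]cyclohex-2-en-1-one
Conditions: Bu3SnH (slow addition), AIBN, 4 (5 equiv), PhH, 80 °C; then I2 (5 mol%), CH2Cl2, rt
Reagents that add atoms: pent-1-yn-3-one (4), CCC(=O)C#C
Why: Giese reaction: the tertiary radical adds to the terminal alkyne carbon of the ynone (kept in excess so that hydrostannation stays minor) and creates the quaternary C11, iodine then converges the enone geometry on E, and no stereocentre is formed.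

Step 4
Reactants: 5 (S)-3-methyl-5-[(E)-2-methyl-5-oxohept-3-en-2-yl]cyclohex-2-en-1-one; 6 bis(pinacolato)diboron
Product: 8 (5S)-5-(3-hydroxy-2-methyl-5-oxoheptan-2-yl)-3-methylcyclohex-2-en-1-one, via pinacol boronate 7 (not isolated)
Conditions: CuCl (5 mol%), NaOtBu (10 mol%), DPEphos, 6 (1.1 equiv), MeOH, THF, rt; then NaBO3·4H2O, THF/H2O, rt
Reagents that add atoms: bis(pinacolato)diboron (6), CC1(C)OB(OC1(C)C)B1OC(C)(C)C(C)(C)O1; sodium perborate, [Na+].[Na+].O[B-]1(O)OO[B-](O)(O)OO1
Why: Copper-catalysed conjugate borylation followed by oxidation should be selective for the β-monosubstituted acyclic enone over the β,β-disubstituted ring enone, and C1 forms as both epimers, which is harmless because the centre is erased in step 7.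

Step 5
Reactants: 8 (5S)-5-(3-hydroxy-2-methyl-5-oxoheptan-2-yl)-3-methylcyclohex-2-en-1-one
Product: 9 tert-butyldimethylsilyl ether of 8
Conditions: TBSOTf, 2,6-lutidine, CH2Cl2, −78 to 0 °C
Reagents that add atoms: tert-butyldimethylsilyl triflate, CC(C)(C)[Si](C)(C)OS(=O)(=O)C(F)(F)F
Why: Silylation with the silyl triflate and a hindered base should protect the neopentyl-type alcohol without retro-aldol cleavage or elimination, and the bulky ether shields the C2 side of the chain ketone for the next step.

Step 6
Reactants: 9 tert-butyldimethylsilyl ether of 8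
Product: 11 cis-fused bicyclo[5.4.0] silyloxy diketone (ring A enone; ring C with C1-OTBS and C3 ketone; C4-H), via bis(trimethylsilyl enol ether) 10 (not isolated)
Conditions: TMSCl, NaI, Et3N, MeCN, rt; then (NH4)2Ce(NO3)6 (2.2 equiv), NaHCO3, MeCN, −30 to 0 °C
Reagents that add atoms: none
Why: Oxidative cross-coupling of a silyl enol ether with a silyl dienol ether: thermodynamic silylation should give the ring A 1-silyloxy-1,3-diene and the chain enol ether on the ethyl side, tetravalent cerium then gives the C4 α-keto radical, which adds 7-exo to the diene terminus C9 (C7 is out of reach of the tether) before oxidation and loss of silyl restore the enone; C9 is expected cis to C11 through the tether and is equilibrated in step 7 in any case.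

Step 7
Reactants: 11 cis-fused bicyclo[5.4.0] silyloxy diketone
Product: 13 cis-fused bicyclic epoxy ketone (C1-C2 oxirane on the face of H-9 and H-10; ring A enone; C4-H), via bis-enone 12 (not isolated)
Conditions: DBU, PhMe, 80 °C; then t-BuOOH (in decane), 0 °C to rt
Reagents that add atoms: tert-butyl hydroperoxide, CC(C)(C)OO
Why: E1cB loss of silanolate gives the cycloheptenone, DBU equilibrates the γ-epimerizable C9 to the cis-fused isomer (an axial C4 on C9 avoids A(1,2) strain with the C8 methyl), and Weitz–Scheffer epoxidation should take the less substituted ring C enone from its convex face, anti to ring A, which sets C1 and C2 with the oxygen on the side of H-9 and H-10.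

Step 8
Reactants: 13 cis-fused bicyclic epoxy ketone
Product: 15 tricyclic epoxy diketone (rings A, B and C; C1-C2 oxirane; C3 and C6 ketones), via dilithium bis-enolate 14 (not isolated)
Conditions: LiN(iPr)2 (2.3 equiv), THF, −78 °C; then Fe(acac)3 (2.2 equiv), THF, −78 °C to rt
Reagents that add atoms: none
Why: LiN(iPr)2 removes the only kinetically accessible acidic hydrogens, C4–H of the epoxy ketone (C2 is an oxirane carbon and does not enolize at −78 °C) and one C5–H of the cyclohexenone (α′ site), to give bis-enolate 14; trivalent iron oxidizes the more electron-rich tetrasubstituted C3=C4 enolate to a tertiary α-keto radical at C4, which adds to C5 of the neighbouring enolate, and a second electron transfer from the resulting ketyl radical anion gives the 1,4-diketone. The closest known reaction type is the intramolecular oxidative coupling of carbonyl bis-enolates by trivalent iron or divalent copper, routine for five- and six-membered rings and precedented for cyclobutane-1,2-dicarbonyl compounds from adipate-type dienolates, so the four-membered closure is rare but not new in kind. Ring B closes in a 4-exo-trig mode (C4 attacks C5 of the C5=C6 enolate and C6 stays outside the new ring) and is made irreversible by the fast second oxidation. Both new stereocentres are dictated by the cis-fused bicycle: C4 hangs axially from C9 on the face that also carries C5, so the bond can form only on that face, which turns the C4 methyl toward the C6–C8 bridge and C3 toward C11, while C5 becomes a bridgehead. The step needs regioselective double enolization, secured by the oxirane that blocks C2 (a C2 enolate would instead join C5 and close a five-membered ring), and it needs C4 and C5 close together, secured by the cis ring fusion set in step 7; Fe(acac)3 is chosen because it is not Lewis acidic toward the oxirane. Neither new centre can enolize afterwards, so the product is not eroded by epimerization.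

Step 9
Reactants: 15 tricyclic epoxy diketone
Product: 16 tricyclic C1-hydroxy C3,C6-diketone
Conditions: PhSeSePh, NaBH4, EtOH; AcOH; 0 °C
Reagents that add atoms: none
Why: Reductive cleavage of the α,β-epoxy ketone by the selenolate–borate (selenolate opens the oxirane at C2 and a second selenolate removes selenium) should leave the C1–O bond and its configuration untouched and spare the cyclobutane 1,4-diketone, which a one-electron reductant could fragment.

Step 10
Reactants: 16 tricyclic C1-hydroxy C3,C6-diketone; 17 methacrolein
Product: 18 C1 methacrylate C3 alcohol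
Conditions: SmI2 (0.3 equiv) premixed with PhCHO (0.3 equiv), 17 (8 equiv), BHT, THF, −10 °C
Reagents that add atoms: methacrolein (17), CC(=C)C=O
Why: Evans–Tishchenko reaction: the trivalent samarium alkoxide of 16 adds to the non-enolizable aldehyde and the hemiacetal delivers hydride to C3 through a six-membered chelate on the face of the C1 oxygen, which should give the 1,3-anti diol monoester with the methacryloyl group on O1, the new C3 hydroxyl trans to it and the ring A enone untouched.

Step 11
Reactants: 18 C1 methacrylate C3 alcohol; 19 isobutyric anhydride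
Product: 20 CNP0214356.1
Conditions: 19 (3 equiv), DMAP, Et3N, CH2Cl2, rt
Reagents that add atoms: isobutyric anhydride (19), CC(C)C(=O)OC(=O)C(C)C
Why: DMAP-catalysed acylation of the remaining neopentyl-type secondary alcohol should complete the diester without touching the methacrylate or the enone.

**Compound list**

1 | (+)-3-carene, (1S,6R)-3,7,7-trimethylbicyclo[4.1.0]hept-3-ene | CC1=CC[C@@H]2[C@H](C1)C2(C)C | starting material
2 | car-3-en-5-one (carene with C=O next to the cyclopropane, conjugated to the ring alkene) | CC1=CC(=O)[C@@H]2[C@H](C1)C2(C)C | intermediate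
3 | (S)-5-(2-bromopropan-2-yl)-3-methylcyclohex-2-en-1-one | CC1=CC(=O)C[C@H](C1)C(C)(C)Br | intermediate
4 | pent-1-yn-3-one | CCC(=O)C#C | starting material
5 | (S)-3-methyl-5-[(E)-2-methyl-5-oxohept-3-en-2-yl]cyclohex-2-en-1-one | CC1=CC(=O)C[C@H](C1)C(C)(C)/C=C/C(=O)CC | intermediate
6 | bis(pinacolato)diboron | CC1(C)OB(OC1(C)C)B1OC(C)(C)C(C)(C)O1 | starting material
7 | pinacol boronate of 5 (boron on the chain carbon next to CMe2, both epimers; not isolated) | CC1=CC(=O)C[C@H](C1)C(C)(C)C(CC(=O)CC)B1OC(C)(C)C(C)(C)O1 | intermediate
8 | (5S)-5-(3-hydroxy-2-methyl-5-oxoheptan-2-yl)-3-methylcyclohex-2-en-1-one (both carbinol epimers) | CC1=CC(=O)C[C@H](C1)C(C)(C)C(O)CC(=O)CC | intermediate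
9 | tert-butyldimethylsilyl ether of 8 | CC1=CC(=O)C[C@H](C1)C(C)(C)C(CC(=O)CC)O[Si](C)(C)C(C)(C)C | intermediate
10 | bis(trimethylsilyl enol ether) of 9 (ring A 1-silyloxy-1,3-diene; chain enol ether toward the ethyl group; not isolated) | C[Si](C)(C)OC1=CC(C)=C[C@@H](C1)C(C)(C)C(O[Si](C)(C)C(C)(C)C)CC(O[Si](C)(C)C)=CC | intermediate
11 | cis-fused bicyclo[5.4.0] silyloxy diketone: ring A enone, ring C with C1–OTBS, C3=O and C4–H(CH3), H-9 and H-10 cis (epimers at C1 and C4) | CC(C)(C)[Si](C)(C)OC1CC(=O)C(C)[C@H]2C(C)=CC(=O)C[C@H]2C1(C)C | intermediate
12 | cis-fused bicyclic bis-enone: ring A enone and ring C C1=C2–C3=O (C4 epimers; not isolated) | C1=CC(=O)C(C)[C@H]2C(C)=CC(=O)C[C@H]2C1(C)C | intermediate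
13 | cis-fused bicyclic epoxy ketone: C1–C2 oxirane on the face of H-9 and H-10, C3=O, ring A enone (C4 epimers) | O=C1[C@H]2O[C@H]2C(C)(C)[C@@H]3CC(=O)C=C(C)[C@@H]3C1C | intermediate
14 | dilithium bis-enolate of 13 (C3=C4 and C5=C6 enolates; not isolated) | [Li+].[Li+].[O-]C1=C(C)[C@H]2C(C)=CC([O-])=C[C@H]2C(C)(C)[C@@H]3O[C@H]13 | intermediate
15 | tricyclic epoxy diketone: rings A, B and C, C1–C2 oxirane, C3=O, C6=O, C4 quaternary | O1[C@@H]2[C@H]1C(=O)[C@@]3(C)[C@@H]4C(=O)C=C(C)[C@H]3[C@@H]4C2(C)C | intermediate
16 | tricyclic C1-hydroxy C3,C6-diketone | O[C@@H]1CC(=O)[C@@]2(C)[C@@H]3C(=O)C=C(C)[C@H]2[C@@H]3C1(C)C | intermediate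
17 | methacrolein (2-methylprop-2-enal) | CC(=C)C=O | starting material
18 | C1 methacrylate C3 alcohol (C1–O and C3–O trans on ring C) | C=C(C)C(=O)O[C@@H]1C[C@@H](O)[C@@]2(C)[C@@H]3C(=O)C=C(C)[C@H]2[C@@H]3C1(C)C | intermediate
19 | isobutyric anhydride | CC(C)C(=O)OC(=O)C(C)C | starting material
20 | CNP0214356.1 | C=C(C)C(=O)O[C@@H]1C[C@@H](OC(=O)C(C)C)[C@@]2(C)[C@@H]3C(=O)C=C(C)[C@H]2[C@@H]3C1(C)C | target

**Step count**

Total: 11 steps. Longest linear sequence: 11 steps from 1.

**Steps most likely to fail**

1. Step 8 (key step). The four-membered ring may not close: the C4 radical can be over-oxidized or couple between molecules before it reaches C5, deprotonation of the hindered C4–H may lag, and the C5 enolate could open the oxirane if the mixture warms before oxidation. The fallback sets out from 13 and ties the two enolate oxygens together before oxidation. LiN(iPr)2 followed by iPr2SiCl2 should give the diisopropylsilylene-bridged bis(dienol ether) F1. Its oxidation with (NH4)2Ce(NO3)6 and NaHCO3 in MeCN at −30 °C (silicon-tethered oxidative enol ether coupling through the radical cation) holds C4 and C5 syn while the bond forms. The route is rejoined at 15.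

2. Step 6. Silylation may favour the exocyclic dienol ether of ring A or the wrong chain enol ether, the dienol ether may be oxidized on to a dienone or phenol, and the seven-membered closure may be slower than these paths. The fallback is polar and sets out from 9. Allylic oxidation of the enone γ-methylene with Rh2(cap)4 and t-BuOOH should give the ene-dione F2. Soft enolization of the chain ketone on its ethyl side (TiCl4, Bu3N, CH2Cl2, −78 °C) gives the trichlorotitanium enolate F3, which adds intramolecularly to the C9 ketone to give the bicyclic tertiary γ-hydroxy enone F4. Reductive removal of the γ-hydroxyl (SmI2, THF/HMPA, t-BuOH; vinylogous ketol reduction) brings the route back to 11.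

3. Step 7. Facial selectivity in the epoxidation may be poor because the gem-dimethyl group flanks both faces of C1, equilibration of the ring fusion may be incomplete, and the hydroperoxide may also attack the ring A enone. The fallback sets out from 12, isolated after the DBU treatment, and moves the C1 oxygen behind the key step under reagent control. LiN(iPr)2 gives the dilithium bis-dienolate F5 (only C4–H and C5–H are acidic), and Fe(acac)3 couples it to the tricyclic diene-dione F6. Conjugate borylation of the ring C enone with 6, CuCl, NaOtBu and a chiral Josiphos-type bisphosphine gives the C1 pinacol boronate F7; the ligand enantiomer is chosen on the substrate, since the two faces of this enone are almost equivalent once ring B is closed. Oxidation with NaBO3·4H2O rejoins the route at 16.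

Further compounds
F1 | step 8 | diisopropylsilylene-bridged bis(dienol ether) of 13 | CC(C)[Si]1(C(C)C)OC2=C(C)[C@H]3C(C)=CC(O1)=C[C@H]3C(C)(C)[C@@H]4O[C@H]24
F2 | step 6 | ene-dione from γ-oxidation of 9 (ring A 2-methylcyclohex-2-ene-1,4-dione) | CC1=CC(=O)C[C@H](C1=O)C(C)(C)C(CC(=O)CC)O[Si](C)(C)C(C)(C)C
F3 | step 6 | trichlorotitanium enolate of F2 (chain ketone, ethyl side; not isolated) | CC=C(O[Ti](Cl)(Cl)Cl)CC(O[Si](C)(C)C(C)(C)C)C(C)(C)[C@@H]1CC(=O)C=C(C)C1=O
F4 | step 6 | bicyclic tertiary γ-hydroxy enone (C9–OH aldol adduct) | CC(C)(C)[Si](C)(C)OC1CC(=O)C(C)[C@@]2(O)C(C)=CC(=O)C[C@H]2C1(C)C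
F5 | step 7 | dilithium bis-dienolate of 12 (not isolated) | [Li+].[Li+].[O-]C1=C(C)[C@H]2C(C)=CC([O-])=C[C@H]2C(C)(C)C=C1
F6 | step 7 | tricyclic diene-dione (ring C C1=C2–C3=O) | C1=CC(=O)[C@@]2(C)[C@@H]3C(=O)C=C(C)[C@H]2[C@@H]3C1(C)C
F7 | step 7 | C1 pinacol boronate of the tricyclic diketone (not isolated) | CC1(C)OB(OC1(C)C)[C@@H]2CC(=O)[C@@]3(C)[C@@H]4C(=O)C=C(C)[C@H]3[C@@H]4C2(C)C
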